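The hydrindene core's ring B (C3a–C4–C5–C6–C7–C7a) is built one carbon short. As a cyclopentenone it has C3a as its β-carbon, so an intramolecular Alder-ene reaction closes ring A and sets the contra-steric all-cis C3/C3a/C7a array. The key step then inserts C5. Dibromocarbene adds to the tetrasubstituted silyl enol ether of the cis-diquinane and the cyclopropane opens. One operation gives six-membered ring B, the C4=C5 alkene next to the C6 oxygen, and a C5–Br bond. It exploits that C5 alone is alkene carbon, carbinol neighbour and anchor of the eleven-membered bridge. Suzuki coupling (C7'–C5) and Nozaki–Hiyama–Kishi closure (C1'–C2') then complete that bridge.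

Key step: step 7

Remark (atom labels, used for all intermediates): the core is numbered as indene. Ring A = C1, C2, C3, C3a, C7a. Ring B = C3a, C4, C5, C6, C7, C7a. CH3 groups sit on C4 and C7a, OH groups on C6 and C7. The bridge is C3–C1'(=CH2)–C2'(OAc)–C3'–C4'–C5'(CH3)–C6'–C7'–C5. Target configuration: 3R, 3aS, 6R, 7R, 7aS, 2'R, 5'R. Both antipodes of β-citronellene are taken as commercial.

Step 1
Reactants: 1 3-ethoxycyclopent-2-en-1-one; 2 5-bromo-2-methylpent-2-ene
Product: 4 3-(4-methylpent-3-en-1-yl)cyclopent-2-en-1-one, via homoprenylmagnesium bromide 3 (not isolated)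
Conditions: 2, Mg, THF, reflux; then 1, 0 °C → rt; 1 M HCl
Reagents that add atoms: none
Why: Stork–Danheiser transposition, in which 1,2-addition of the Grignard reagent to the vinylogous ester and acidic hydrolysis/dehydration give the 3-alkyl enone; no stereocentre is formed.

Step 2
Reactants: 4 3-(4-methylpent-3-en-1-yl)cyclopent-2-en-1-one
Product: 5 (S)-3-methyl-3-(4-methylpent-3-en-1-yl)cyclopentan-1-one
Conditions: Me3Al, Cu(O2CC4H3S) (5 mol %), enantiopure N,N-bis[1-(naphthalen-2-yl)ethyl]-P,P-diphenylphosphinous amide (10 mol %), Et2O, −30 °C; aq. HCl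
Reagents that add atoms: trimethylaluminium C[Al](C)C
Why: Copper-catalysed asymmetric conjugate addition of a trialkylaluminium to a β-substituted cyclopentenone; the chiral copper–phosphinamine complex differentiates the enone faces and should set the quaternary C7a as S (ligand antipode chosen accordingly).

Step 3
Reactants: 5 (S)-3-methyl-3-(4-methylpent-3-en-1-yl)cyclopentan-1-one
Product: 6 (4S)-2,4-dimethyl-4-(4-methylpent-3-en-1-yl)cyclopentan-1-one (C2 epimers)
Conditions: LiN(iPr)2, THF, −78 °C; MeI, −78 → 0 °C
Reagents that add atoms: iodomethane CI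
Why: Kinetic enolate alkylation; the α-CH2 next to the quaternary carbon is neopentyl, so deprotonation and methylation occur at the remote α-carbon (future C4), whose configuration is erased in step 4.

Step 4
Reactants: 6 (4S)-2,4-dimethyl-4-(4-methylpent-3-en-1-yl)cyclopentan-1-one
Product: 7 (R)-2,4-dimethyl-4-(4-methylpent-3-en-1-yl)cyclopent-2-en-1-one
Conditions: IBX (2-iodoxybenzoic acid), DMSO–PhF, 75 °C
Reagents that add atoms: none
Why: IBX dehydrogenation of a ketone; the quaternary C7a carries no hydrogen, so ring unsaturation can arise only between C4 and C3a, and C7a is untouched.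

Step 5
Reactants: 7 (R)-2,4-dimethyl-4-(4-methylpent-3-en-1-yl)cyclopent-2-en-1-one
Product: 8 cis-diquinane ketone bearing the concave-face C3 isopropenyl group
Conditions: toluene (0.02 M, BHT), sealed tube, 250 °C
Reagents that add atoms: none
Why: Thermal intramolecular Alder-ene reaction of a 1,6-diene (enone C4=C3a as enophile, prenyl unit as ene); the tether on C7a reaches only one face of C3a, which makes the fusion cis, and because an allylic methyl hydrogen must be handed to C4 in the same six-centre transition state the new isopropenyl group is forced under ring B, cis to C4, which sets C3a (S) and C3 (R).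

Step 6
Reactants: 8 cis-diquinane ketone
Product: 9 tetrasubstituted trimethylsilyl enol ether (C6=C4) of 8
Conditions: Me3SiOTf, Et3N, CH2Cl2, 0 °C → rt
Reagents that add atoms: trimethylsilyl triflate C[Si](C)(C)OS(=O)(=O)C(F)(F)F
Why: Soft enolisation under equilibrating conditions gives the more substituted silyl enol ether, while the alternative toward C7 is disfavoured by the adjacent quaternary C7a; C3, C3a and C7a are not affected.

Step 7
Reactants: 9 tetrasubstituted trimethylsilyl enol ether
Product: 11 5-bromo-4,7a-dimethyl-3-isopropenyl-cis-hexahydroinden-6-one, via dibromocyclopropane adduct 10 (not isolated)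
Conditions: CHBr3 (1.05 equiv), KOtBu, pentane, −30 → 0 °C; filter; toluene, 80 °C
Reagents that add atoms: bromoform BrC(Br)Br
Why: Dibromocarbene from α-elimination of CHBr3 adds in a concerted cheletropic [2+1] step to the C6=C4 silyl enol ether from the convex face to give 10, whose bromide lying over the five-membered ring ionises while the C6–C4 bond opens in a disrotatory two-electron electrocyclic sense, and loss of Me3SiBr from the 2-bromo-oxyallyl cation leaves the 2-bromoenone. The closest known reaction type is the dihalocarbene one-carbon ring expansion of cyclic silyl enol ethers to 2-halocycloalk-2-enones. The only ring closed is the transient cyclopropane ([2+1] addition); ring B is not closed anew but grows from five to six atoms by cleavage of the zero-bridge bond, so that C5 comes to lie between C6 and C4. No new stereocentre survives because C6, C5 and C4 all end sp2, and C3, C3a and C7a are retained because no bond to them is broken and the base is filtered off before warming. The regiochemistry is fixed by the position of the enol ether made in step 6, and the chemoselectivity over the isopropenyl group rests on the much higher nucleophilicity of the tetrasubstituted silyl enol ether toward the electrophilic carbene and on the single equivalent of CHBr3. The carbonyl thereby moves one atom away from C4, and C5 is delivered with the halogen needed for attaching the bridge.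

Step 8
Reactants: 12 (S)-β-citronellene
Product: 14 (S)-6,6-dimethoxy-3-methylhex-1-ene, via (S)-4-methylhex-5-enal 13 (not isolated)
Conditions: O3 (1 equiv), CH2Cl2, −78 °C; Me2S; then HC(OMe)3, TsOH (cat.), rt
Reagents that add atoms: ozone [O-][O+]=O (oxygen of 13 only); trimethyl orthoformate COC(OC)OC
Why: Chemoselective ozonolysis of the electron-rich trisubstituted alkene in the presence of the vinyl group, followed by acetalisation; the C5' stereocentre comes unchanged from the chiral pool.

Step 9
Reactants: 11 bromo-hydrindenone; 14 (S)-6,6-dimethoxy-3-methylhex-1-ene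
Product: 16 C5-alkylated hydrindenone carrying the C7'–C2' acetal chain, via B-alkyl-9-BBN borane 15 (not isolated)
Conditions: 14, 9-BBN-H (1.0 equiv), THF, rt; then 11, PdCl2(dppf) (5 mol %), AsPh3, Cs2CO3, DMF–H2O, rt
Reagents that add atoms: none
Why: B-alkyl Suzuki–Miyaura coupling; anti-Markovnikov hydroboration is finished before 11 is added, so the isopropenyl group is spared, and the activated 2-bromoenone undergoes ready oxidative addition to zerovalent palladium; no stereocentre is touched.

Step 10
Reactants: 16 C5-alkylated hydrindenone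
Product: 17 (7R)-7-hydroxy enone
Conditions: KN(SiMe3)2, THF, −78 °C; 2-(phenylsulfonyl)-3-phenyloxaziridine; AcOH
Reagents that add atoms: 2-(phenylsulfonyl)-3-phenyloxaziridine O=S(=O)(c1ccccc1)N1OC1c1ccccc1
Why: Kinetic cross-conjugated (α') enolate formation and oxaziridine enolate hydroxylation; oxygen should arrive at C7 from the convex face, syn to the angular CH3, because the concave face is screened by ring A and the pseudo-axial C3 branch.

Step 11
Reactants: 17 (7R)-7-hydroxy enone
Product: 18 (6R,7R)-trans-diol
Conditions: Me4NBH(OAc)3, anhydrous MeCN–AcOH, −30 °C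
Reagents that add atoms: none
Why: Saksena–Evans hydroxyl-directed reduction; the C7 hydroxyl binds boron and hands hydride to the C6 carbonyl on its own (convex) face, so the new C6 hydroxyl ends on the opposite face (trans-diol) with clean 1,2-selectivity.

Step 12
Reactants: 18 (6R,7R)-trans-diol
Product: 19 6,7-O-(tetraisopropyldisiloxane-1,3-diyl) ether
Conditions: (iPr2SiCl)2O, imidazole, DMF, rt
Reagents that add atoms: 1,3-dichloro-1,1,3,3-tetraisopropyldisiloxane CC(C)[Si](Cl)(C(C)C)O[Si](Cl)(C(C)C)C(C)C
Why: Disiloxane bridging of a trans-diequatorial vicinal diol; the allylic C6 hydroxyl is silylated first and the hindered C7 hydroxyl closes the seven-membered ring intramolecularly, under chloride conditions that leave the acetal alone.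

Step 13
Reactants: 19 disiloxane-protected diene acetal
Product: 20 C3 methyl ketone
Conditions: OsO4 (2 mol %), NaIO4, 2,6-lutidine, dioxane–H2O, rt
Reagents that add atoms: sodium periodate [Na+].[O-]I(=O)(=O)=O
Why: Lemieux–Johnson oxidation; OsO4 selects the unhindered 1,1-disubstituted alkene over the tetrasubstituted C4=C5 bond, and the buffered neutral medium spares the acetal and the epimerisable C3.

Step 14
Reactants: 20 C3 methyl ketone
Product: 21 C1' alkenyl triflate
Conditions: KN(SiMe3)2, THF, −78 °C; PhNTf2; AcOH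
Reagents that add atoms: N-phenylbis(trifluoromethanesulfonimide) O=S(=O)(N(c1ccccc1)S(=O)(=O)C(F)(F)F)C(F)(F)F
Why: Irreversible kinetic deprotonation at the unhindered CH3 rather than at the C3 methine, then O-triflation, gives the 1,1-disubstituted alkenyl triflate without epimerising C3.

Step 15
Reactants: 21 C1' alkenyl triflate
Product: 22 triflate aldehyde (C2' = CHO)
Conditions: LiBF4, wet MeCN, rt
Reagents that add atoms: water O
Why: Mild Lewis-acid-assisted hydrolysis of the dimethyl acetal, which the alkenyl triflate and the disiloxane tolerate.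

Step 16
Reactants: 22 triflate aldehyde
Product: 23 bridged allylic alcohol (both C2' epimers)
Conditions: CrCl2 (10 equiv), NiCl2 (cat.), DMSO–THF, rt, slow addition (final 2 mM)
Reagents that add atoms: none
Why: Intramolecular Nozaki–Hiyama–Kishi reaction; zerovalent nickel inserts into the C–OTf bond, transmetalation gives an alkenyl species of trivalent chromium that adds only to the aldehyde, and the cis C3/C4 arrangement on the rigid core holds both ends on one face for closure of the eleven-membered ring.

Step 17
Reactants: 23 bridged allylic alcohol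
Product: 24 bridged α-methylene ketone
Conditions: DMP [1,1,1-triacetoxy-1λ5,2-benziodoxol-3(1H)-one], CH2Cl2, 0 °C → rt
Reagents that add atoms: none
Why: Dess–Martin oxidation under neutral conditions funnels both C2' epimers into one enone without touching C3.

Step 18
Reactants: 24 bridged α-methylene ketone
Product: 25 (2'R)-allylic alcohol
Conditions: (S)-2-methyl-CBS-oxazaborolidine (30 mol %), catecholborane, toluene, −78 °C
Reagents that add atoms: none
Why: Corey–Bakshi–Shibata reduction; the branched alkenyl group C1' acts as the large and C3'H2 as the small substituent, so the (S)-catalyst should deliver the (R)-carbinol by reagent control, and catecholborane at low temperature avoids hydroboration.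

Step 19
Reactants: 25 (2'R)-allylic alcohol
Product: 26 (2'R)-acetate
Conditions: Ac2O, pyridine, DMAP (cat.), CH2Cl2, 0 °C → rt
Reagents that add atoms: acetic anhydride CC(=O)OC(C)=O
Why: DMAP-catalysed acylation of the only free hydroxyl with retention at C2'.

Step 20
Reactants: 26 (2'R)-acetate
Product: 27 target CNP0192310.3
Conditions: HF·pyridine, THF, 0 °C → rt
Reagents that add atoms: none
Why: Fluoride-induced cleavage of the disiloxane frees the C6/C7 diol under mildly acidic conditions that leave the allylic acetate and both alkenes intact.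

Compound list
1 | 3-ethoxycyclopent-2-en-1-one | CCOC1=CC(=O)CC1 | starting material
2 | 5-bromo-2-methylpent-2-ene | CC(C)=CCCBr | starting material
3 | (4-methylpent-3-en-1-yl)magnesium bromide | CC(C)=CCC[Mg]Br | intermediate
4 | 3-(4-methylpent-3-en-1-yl)cyclopent-2-en-1-one | O=C1C=C(CCC=C(C)C)CC1 | intermediate
5 | (S)-3-methyl-3-(4-methylpent-3-en-1-yl)cyclopentan-1-one | O=C1CC[C@](C)(CCC=C(C)C)C1 | intermediate
6 | (4S)-2,4-dimethyl-4-(4-methylpent-3-en-1-yl)cyclopentan-1-one, C2 epimers | O=C1C(C)C[C@](C)(CCC=C(C)C)C1 | intermediate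
7 | (R)-2,4-dimethyl-4-(4-methylpent-3-en-1-yl)cyclopent-2-en-1-one | O=C1C(C)=C[C@](C)(CCC=C(C)C)C1 | intermediate
8 | 1,3a-dimethyl-6-(prop-1-en-2-yl)hexahydropentalen-2(1H)-one; cis-fused, C3a-H, C7a-CH3 and C4-CH3 on the convex face, isopropenyl on C3 on the concave face cis to C4 | O=C1[C@@H](C)[C@@H]2[C@H](C(C)=C)CC[C@]2(C)C1 | intermediate
9 | trimethylsilyl enol ether of 8 with the tetrasubstituted C6=C4 double bond | C[Si](C)(C)OC1=C(C)[C@@H]2[C@H](C(C)=C)CC[C@]2(C)C1 | intermediate
10 | convex-face dibromocarbene adduct of 9 (1-siloxy-6,6-dibromobicyclo[3.1.0]hexane fused to ring A) | C[Si](C)(C)O[C@]12C(Br)(Br)[C@@]1(C)[C@@H]3[C@H](C(C)=C)CC[C@]3(C)C2 | intermediate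
11 | 5-bromo-4,7a-dimethyl-3-(prop-1-en-2-yl)-1,2,3,3a,7,7a-hexahydro-6H-inden-6-one; cis-fused, isopropenyl cis to C4 | O=C1C(Br)=C(C)[C@@H]2[C@H](C(C)=C)CC[C@]2(C)C1 | intermediate
12 | (S)-β-citronellene, (3S)-3,7-dimethylocta-1,6-diene | CC(C)=CCC[C@H](C)C=C | starting material
13 | (S)-4-methylhex-5-enal | O=CCC[C@H](C)C=C | intermediate
14 | (S)-6,6-dimethoxy-3-methylhex-1-ene | COC(OC)CC[C@H](C)C=C | intermediate
15 | 9-[(R)-6,6-dimethoxy-3-methylhexyl]-9-borabicyclo[3.3.1]nonane | COC(OC)CC[C@H](C)CCB1C2CCCC1CCC2 | intermediate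
16 | 11 with Br replaced by the (R)-6,6-dimethoxy-3-methylhexyl chain on C5 | COC(OC)CC[C@H](C)CCC1=C(C)[C@@H]2[C@H](C(C)=C)CC[C@]2(C)CC1=O | intermediate
17 | 7-hydroxy derivative of 16, OH cis to the C7a methyl (7R) | COC(OC)CC[C@H](C)CCC1=C(C)[C@@H]2[C@H](C(C)=C)CC[C@]2(C)[C@@H](O)C1=O | intermediate
18 | (6R,7R)-trans-diol from 17 | COC(OC)CC[C@H](C)CCC1=C(C)[C@@H]2[C@H](C(C)=C)CC[C@]2(C)[C@@H](O)[C@@H]1O | intermediate
19 | 6,7-O-(1,1,3,3-tetraisopropyldisiloxane-1,3-diyl) derivative of 18 | COC(OC)CC[C@H](C)CCC1=C(C)[C@@H]2[C@H](C(C)=C)CC[C@]2(C)[C@H]3O[Si](C(C)C)(C(C)C)O[Si](C(C)C)(C(C)C)O[C@H]13 | intermediate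
20 | methyl ketone (acetyl on C3, concave face) from 19 | COC(OC)CC[C@H](C)CCC1=C(C)[C@@H]2[C@H](C(C)=O)CC[C@]2(C)[C@H]3O[Si](C(C)C)(C(C)C)O[Si](C(C)C)(C(C)C)O[C@H]13 | intermediate
21 | 1-(trifluoromethylsulfonyloxy)vinyl derivative (C1' triflate) of 20 | COC(OC)CC[C@H](C)CCC1=C(C)[C@@H]2[C@H](C(=C)OS(=O)(=O)C(F)(F)F)CC[C@]2(C)[C@H]3O[Si](C(C)C)(C(C)C)O[Si](C(C)C)(C(C)C)O[C@H]13 | intermediate
22 | triflate aldehyde (C2' = CHO) | O=CCC[C@H](C)CCC1=C(C)[C@@H]2[C@H](C(=C)OS(=O)(=O)C(F)(F)F)CC[C@]2(C)[C@H]3O[Si](C(C)C)(C(C)C)O[Si](C(C)C)(C(C)C)O[C@H]13 | intermediate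
23 | bridged tricyclic allylic alcohol, C2' epimers, diol as disiloxane | C=C1C(O)CC[C@H](C)CCC2=C(C)[C@@H]3[C@H]1CC[C@]3(C)[C@H]4O[Si](C(C)C)(C(C)C)O[Si](C(C)C)(C(C)C)O[C@H]24 | intermediate
24 | bridged α-methylene ketone (C2' = C=O) | C=C1C(=O)CC[C@H](C)CCC2=C(C)[C@@H]3[C@H]1CC[C@]3(C)[C@H]4O[Si](C(C)C)(C(C)C)O[Si](C(C)C)(C(C)C)O[C@H]24 | intermediate
25 | (2'R)-allylic alcohol | C=C1[C@H](O)CC[C@H](C)CCC2=C(C)[C@@H]3[C@H]1CC[C@]3(C)[C@H]4O[Si](C(C)C)(C(C)C)O[Si](C(C)C)(C(C)C)O[C@H]24 | intermediate
26 | (2'R)-acetate, diol as disiloxane | C=C1[C@H](OC(C)=O)CC[C@H](C)CCC2=C(C)[C@@H]3[C@H]1CC[C@]3(C)[C@H]4O[Si](C(C)C)(C(C)C)O[Si](C(C)C)(C(C)C)O[C@H]24 | intermediate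
27 | CNP0192310.3 (3R,3aS,6R,7R,7aS,2'R,5'R) | C=C1[C@H](OC(C)=O)CC[C@H](C)CCC2=C(C)[C@@H]3[C@H]1CC[C@]3(C)[C@@H](O)[C@@H]2O | target

Total step count: 20. Longest linear sequence: 19 steps (steps 1–7 and 9–20).

Steps most likely to fail

Step 16. Intermolecular coupling and protodemetalation of the alkenylchromium species may outrun closure of the strained eleven-membered ring. The fallback sets out from 20 and replaces the alkenyl-metal addition by a carbonyl–carbonyl coupling.
- Hydrolysis of the acetal (LiBF4, wet MeCN) gives the keto aldehyde F7.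
- A McMurry-type pinacol macrocyclisation (TiCl3(DME)1.5, Zn(Cu), DME, slow addition, rt) joins C1' and C2' to give the bridged 1,2-diol F8. Its two new centres are irrelevant.
- Dess–Martin oxidation of the secondary hydroxyl gives the tertiary α-hydroxy ketone F9.
- Dehydration toward the methyl group with methyl N-(triethylammoniosulfonyl)carbamate (Burgess dehydration) returns to the route at 24.

Step 5. The ene reaction may need temperatures at which polymerisation of the enone or migration of the prenyl double bond competes. The fallback sets out from 7 and reaches the same bond set in a photochemical way.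
- Irradiation (350 nm, hexane) closes C3–C3a and C1'–C4 in a straight intramolecular [2+2] photocycloaddition to the tricyclic cyclobutyl ketone F1. In F1 the four-membered ring enforces the cis C3/C4 relationship.
- Me3SiI in CH2Cl2 followed by water cleaves the C4–C1' bond to the tertiary iodide F2.
- DBU in warm toluene eliminates HI toward the methyl group and equilibrates C4, coming back to the route at 8.

Step 7. Carbene attack on the isopropenyl group or alkoxide-induced desilylation of the enol ether may compete with cyclopropanation. The fallback sets out from 9 and separates carbon insertion from halogenation.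
- Simmons–Smith methylenation (Et2Zn, CH2I2) gives the siloxycyclopropane F3.
- FeCl3 in DMF opens the zero-bridge bond oxidatively to the ring-enlarged β-chloro ketone F4.
- NaOAc in MeOH eliminates HCl to the 3-methyl enone F5.
- I2/pyridine α-iodination gives the iodoenone F6.
- F6 is coupled with borane 15 under the conditions of step 9 and rejoins the route at 16.

Further compounds
F1 | step 5 | tricyclic [2+2] photoadduct of 7 (bonds C3–C3a and C1'–C4) | O=C1C[C@@]2(C)CC[C@@H]3[C@H]2[C@@]1(C)C3(C)C
F2 | step 5 | diquinane ketone with a 2-iodopropan-2-yl group on C3 (concave face) | O=C1C(C)[C@@H]2[C@H](C(C)(C)I)CC[C@]2(C)C1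
F3 | step 7 | siloxycyclopropane from methylenation of 9 | C[Si](C)(C)O[C@]12C[C@@]1(C)[C@@H]3[C@H](C(C)=C)CC[C@]3(C)C2
F4 | step 7 | ring-enlarged 4-chloro-4-methyl hydrindan-6-one | O=C1CC(C)(Cl)[C@@H]2[C@H](C(C)=C)CC[C@]2(C)C1
F5 | step 7 | 4,7a-dimethyl-3-isopropenyl-cis-hexahydroinden-6-one (C5–H) | O=C1C=C(C)[C@@H]2[C@H](C(C)=C)CC[C@]2(C)C1
F6 | step 7 | 5-iodo analogue of 11 | O=C1C(I)=C(C)[C@@H]2[C@H](C(C)=C)CC[C@]2(C)C1
F7 | step 16 | keto aldehyde from hydrolysis of 20 | O=CCC[C@H](C)CCC1=C(C)[C@@H]2[C@H](C(C)=O)CC[C@]2(C)[C@H]3O[Si](C(C)C)(C(C)C)O[Si](C(C)C)(C(C)C)O[C@H]13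
F8 | step 16 | bridged C1',C2'-diol (pinacol product, epimers) | CC1(O)C(O)CC[C@H](C)CCC2=C(C)[C@@H]3[C@H]1CC[C@]3(C)[C@H]4O[Si](C(C)C)(C(C)C)O[Si](C(C)C)(C(C)C)O[C@H]24
F9 | step 16 | bridged C1'-hydroxy C2'-ketone | CC1(O)C(=O)CC[C@H](C)CCC2=C(C)[C@@H]3[C@H]1CC[C@]3(C)[C@H]4O[Si](C(C)C)(C(C)C)O[Si](C(C)C)(C(C)C)O[C@H]24
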